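**Retrosynthetic overview**
1. Numbering: ring C1 (heptenyl), C2 (CH2OH), C3 (CHOH), C4 (oxirane CH), C5 (quaternary oxirane C), C6 (C=O); chain C1'–C7'. The plan rests on the unit C2=C1–C1'=C2'. This is a 1-alkenylcyclohex-1-ene in which the tetrasubstituted alkene C1=C2 of the six-membered carbocycle is conjugated with the exocyclic E alkene, which makes it the retron of an enyne metathesis.
2. The target comes from a protected C6-acetoxy epoxycyclohexene by acetate cleavage, oxidation at C6, desilylation and acidolysis of a tert-butyl ester.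
3. That cyclohexene comes from an acyclic epoxy 1,7-enyne and 1-heptene. One ruthenium-carbene cascade makes C1'=C2' (cross step on the alkyne C1≡C1') and C1=C2 (closure on the C2 methylidene).
4. The enyne comes from ethynyl Grignard addition to the C6 aldehyde. Before that, a 2-lithioallyl ether adds to the C3 epoxy aldehyde (sets C3), and Sharpless epoxidation of a Z-allylic alcohol sets C4 and C5.
5. The Z-allylic alcohol comes from Stille allylation of a β-stannyl allylic alcohol. Syn-stannylcupration of an ynoate fixes the alkene geometry and tells C3–OH from C6–O. Ring order: oxirane first (step 8), carbocycle second (step 17).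

Key step: step 17

Remark: C6 is carried from step 15 to step 18 as a mixture of epimers (left undefined in the SMILES) because step 19 makes it sp2, and the side-chain acid is carried as its tert-butyl ester so that acid can release it, since hydroxide would endanger the epoxy dienone.

**Route**

Step 1
Reactants: 1 prop-2-yn-1-ol
Product: 2 4-methoxybenzyl propargyl ether (1-methoxy-4-[(prop-2-yn-1-yloxy)methyl]benzene)
Conditions: NaH, PMBCl, Bu4NI (cat.), THF, 0 °C → rt
Reagents that add atoms: 4-methoxybenzyl chloride, COc1ccc(CCl)cc1
Why: Williamson etherification of the sodium alkoxide with the benzylic chloride (iodide catalysis) should be clean, and the PMB group is chosen because it can later be removed oxidatively beside silyl ethers, an epoxide and a tert-butyl ester.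

Step 2
Reactants: 2 4-methoxybenzyl propargyl ether; 3 ethyl chloroformate
Product: 5 ethyl 4-[(4-methoxybenzyl)oxy]but-2-ynoate, via lithium acetylide 4 (not isolated)
Conditions: n-BuLi, THF, −78 °C; then 3, −78 °C → 0 °C
Reagents that add atoms: none
Why: Deprotonation of the terminal alkyne and C-acylation of acetylide 4 with the chloroformate is the standard entry to 2-ynoates, and it brings in C3 at the ester level while C6 stays a PMB ether, so the two oxygenated termini are told apart from the start.

Step 3
Reactants: 5 ethyl 4-[(4-methoxybenzyl)oxy]but-2-ynoate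
Product: 7 ethyl (E)-4-[(4-methoxybenzyl)oxy]-3-(tributylstannyl)but-2-enoate, via alkenylcopper adduct 6 (not isolated)
Conditions: Bu3SnH, LDA, THF, 0 °C; CuBr·SMe2, −78 °C; then 5, MeOH, THF, −78 °C
Reagents that add atoms: tributyltin hydride, CCCC[SnH](CCCC)CCCC
Why: Stannylcupration of a 2-ynoate adds Sn–Cu syn with tin on the electrophilic β-carbon (C5), and methanol present at −78 °C protonates alkenylcopper 6 before it can isomerise through the allenoate, so that C3 and C6 should end up cis and the tin marks the site of the side chain.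

Step 4
Reactants: 7 ethyl (E)-4-[(4-methoxybenzyl)oxy]-3-(tributylstannyl)but-2-enoate
Product: 8 (E)-4-[(4-methoxybenzyl)oxy]-3-(tributylstannyl)but-2-en-1-ol
Conditions: DIBAL-H (2.2 equiv), CH2Cl2, −78 °C → 0 °C; aqueous work-up
Reagents that add atoms: none
Why: DIBAL-H 1,2-reduction of the enoate gives the allylic alcohol without touching the alkenylstannane, its geometry or the PMB ether.

Step 5
Reactants: 9 tiglic acid [(E)-2-methylbut-2-enoic acid]
Product: 10 tert-butyl tiglate [tert-butyl (E)-2-methylbut-2-enoate]
Conditions: isobutene, H2SO4 (cat.), CH2Cl2, sealed flask, rt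
Reagents that add atoms: isobutene, CC(C)=C
Why: Acid-catalysed addition of the carboxylic acid to isobutene (capture of the tert-butyl cation) esterifies without affecting the conjugated E alkene.

Step 6
Reactants: 10 tert-butyl tiglate
Product: 11 tert-butyl (E)-4-bromo-2-methylbut-2-enoate
Conditions: NBS, AIBN (cat.), PhCF3, reflux
Reagents that add atoms: N-bromosuccinimide, O=C1CCC(=O)N1Br
Why: Wohl–Ziegler bromination runs through the ester-conjugated allyl radical formed by abstraction at C4 and should give mainly the E 4-bromide, which is freed from the 2-(bromomethyl) isomer by chromatography.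

Step 7
Reactants: 8 (E)-4-[(4-methoxybenzyl)oxy]-3-(tributylstannyl)but-2-en-1-ol; 11 tert-butyl (E)-4-bromo-2-methylbut-2-enoate
Product: 12 tert-butyl (2E,5Z)-7-hydroxy-5-{[(4-methoxybenzyl)oxy]methyl}-2-methylhepta-2,5-dienoate
Conditions: Pd2(dba)3 (cat.), AsPh3 (cat.), NMP, rt → 40 °C
Reagents that add atoms: none
Why: Stille coupling of an alkenylstannane with an allylic bromide goes with retention at the C4=C5 alkene and joins the unsubstituted terminus of the π-allylpalladium, and its neutral medium keeps the skipped diene from slipping into conjugation with the ester.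

Step 8
Reactants: 12 tert-butyl (2E,5Z)-7-hydroxy-5-{[(4-methoxybenzyl)oxy]methyl}-2-methylhepta-2,5-dienoate
Product: 13 tert-butyl (E)-4-[(2S,3R)-3-(hydroxymethyl)-2-{[(4-methoxybenzyl)oxy]methyl}oxiran-2-yl]-2-methylbut-2-enoate (route numbering 4R,5S)
Conditions: Ti(OiPr)4 (cat.), D-(−)-diethyl tartrate (cat.), t-BuOOH (decane), 4 Å MS, CH2Cl2, −20 °C
Reagents that add atoms: tert-butyl hydroperoxide, CC(C)(C)OO
Why: Sharpless asymmetric epoxidation: with C3–OH as the only free (hence only directing) hydroxyl, the titanium D-(−)-tartrate complex delivers oxygen to the face that gives 2R epoxy alcohols from 3,3-disubstituted allylic alcohols, the syn addition to the Z alkene sets C4 (R) and C5 (S here) together with C3 and C6 cis on the oxirane, and the electron-poor enoate is not touched.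

Step 9
Reactants: 13 epoxy alcohol (4R,5S)
Product: 14 tert-butyl (E)-4-[(2S,3S)-3-formyl-2-{[(4-methoxybenzyl)oxy]methyl}oxiran-2-yl]-2-methylbut-2-enoate (same spatial arrangement, descriptor at C4 changes by priority)
Conditions: DMP, NaHCO3, CH2Cl2, 0 °C → rt
Reagents that add atoms: none
Why: Buffered Dess–Martin oxidation stops at the aldehyde, and C4 keeps its configuration because enolisation toward an oxirane carbon is strongly disfavoured.

Step 10
Reactants: 15 2-bromoprop-2-en-1-ol
Product: 16 [(2-bromoprop-2-en-1-yl)oxy](tert-butyl)dimethylsilane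
Conditions: TBSCl, imidazole, CH2Cl2, 0 °C → rt
Reagents that add atoms: tert-butyldimethylsilyl chloride, CC(C)(C)[Si](C)(C)Cl
Why: Imidazole-promoted silylation of an unhindered primary alcohol is routine and leaves the vinyl bromide intact.

Step 11
Reactants: 14 C3 epoxy aldehyde; 16 2-bromoallyl TBS ether
Product: 18 anti epoxy alcohol (3R,4R,5S) tert-butyl (E)-4-[(2S,3R)-3-[(1R)-2-{[(tert-butyldimethylsilyl)oxy]methyl}-1-hydroxyprop-2-en-1-yl]-2-{[(4-methoxybenzyl)oxy]methyl}oxiran-2-yl]-2-methylbut-2-enoate, via alkenyllithium 17 (not isolated)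
Conditions: 16, t-BuLi (2 equiv per 16), Et2O, −78 °C; then 14, Et2O, −78 °C; H2O quench at −78 °C
Reagents that add atoms: none
Why: Bromine–lithium exchange gives alkenyllithium 17, which adds 1,2 to the aldehyde at −78 °C far faster than it attacks the hindered tert-butyl enoate, and Felkin–Anh control (C4–O bond antiperiplanar to the incoming nucleophile, the same sense as the Cornforth model), reinforced by the C6 arm cis to the formyl group, should set C3 as R, the anti epoxy alcohol.

Step 12
Reactants: 18 anti epoxy alcohol (3R,4R,5S)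
Product: 19 C3,C2-CH2 bis-TBS ether of 18 (3R,4R,5S), PMB ether at C6–O retained
Conditions: TBSCl, imidazole, DMAP (cat.), DMF, rt → 40 °C
Reagents that add atoms: tert-butyldimethylsilyl chloride, CC(C)(C)[Si](C)(C)Cl
Why: Silylation with the chloride and imidazole protects the secondary allylic alcohol under conditions free of Lewis acid, which avoids the epoxide rearrangements that silyl triflates can trigger.

Step 13
Reactants: 19 bis-TBS PMB ether
Product: 20 C6 primary alcohol (3R,4R,5S)
Conditions: DDQ, CH2Cl2/pH 7 buffer, 0 °C
Reagents that add atoms: none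
Why: DDQ removes the PMB ether by hydride abstraction from the electron-rich benzylic position and hydrolysis of the oxocarbenium ion, a cleavage orthogonal to the silyl ethers, oxirane, alkenes and tert-butyl ester.

Step 14
Reactants: 20 C6 primary alcohol
Product: 21 C6 aldehyde on the quaternary oxirane carbon (3R,4R,5R by priority change)
Conditions: DMP, NaHCO3, CH2Cl2, 0 °C → rt
Reagents that add atoms: none
Why: Dess–Martin oxidation copes with the neopentyl-type primary alcohol, and the aldehyde formed cannot epimerise because C5 bears no hydrogen.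

Step 15
Reactants: 21 C6 aldehyde; 22 ethynylmagnesium bromide
Product: 23 C6 propargylic alcohol (3R,4R,5S; C6 epimers)
Conditions: 22 (0.5 M in THF), THF, −78 °C → −20 °C; aqueous work-up
Reagents that add atoms: none
Why: Grignard 1,2-addition of the acetylide to the aldehyde is much faster than attack on the tert-butyl enoate or the oxirane, and the new C6 stereocentre is left uncontrolled on purpose because step 19 turns it into the ketone.

Step 16
Reactants: 23 C6 propargylic alcohol
Product: 24 acyclic epoxy 1,7-enyne acetate (3R,4R,5S; C6 epimers): C2 methylidene bearing CH2OTBS, C3–OTBS, C4–C5 oxirane carrying the tert-butyl (E)-2-methylbut-2-enoate arm, C6–OAc, terminal alkyne C1≡C1'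
Conditions: Ac2O, DMAP (cat.), pyridine, 0 °C → rt
Reagents that add atoms: acetic anhydride, CC(=O)OC(C)=O
Why: DMAP-catalysed acylation caps the propargylic alcohol as the acetate, which shields ruthenium from the free hydroxyl, adds bulk next to C1 and can later be removed without touching the silyl ethers.

Step 17
Reactants: 24 epoxy 1,7-enyne acetate; 25 1-heptene
Product: 27 protected C6-acetoxy epoxycyclohexene bearing the (E)-hept-1-enyl diene (3R,4R,5S; C6 epimers), via ruthenium vinylcarbene 26 (not isolated)
Conditions: Hoveyda–Grubbs II (10 mol%), 25 (5 equiv, added in portions), toluene (5 mM in 24), 80 °C, Ar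
Reagents that add atoms: none
Why: Mechanism: the hexylidene carbene Ru=CH(C5H11) formed from the catalyst and 25 undergoes [2+2] cycloaddition/cycloreversion with the terminal alkyne of 24 with its carbon on the unhindered terminus C1' (new C1'=C2' bond) and ruthenium on C1, which gives vinylcarbene 26. 26 then engages the C2 methylidene intramolecularly in a second [2+2]/cycloreversion that makes the tetrasubstituted C1=C2 bond and closes the carbocycle in the six-membered exo mode (ring atoms C1–C6, diene arm exocyclic), and the Ru=CH2 released is returned to the hexylidene by 25 with loss of ethylene. The closest known reaction type is the one-pot ring-closing enyne metathesis/cross metathesis of 1,6- and 1,7-enynes with terminal alkenes under second-generation ruthenium carbenes, including closures onto 1,1-disubstituted alkenes. No stereocentre is formed: C3, C4 and C5 are untouched spectators and the C6 mixture is erased in step 19. The step needs carbene addition with carbon at C1' (secured by the branched, acetoxy-bearing C6 next to C1), ring closure faster than capture of 26 by 25 (secured by high dilution, portionwise 25 and the oxirane, which holds C3 and C6 cis and so keeps both reacting ends on one side), E geometry at C1'=C2' (secured by reversible secondary metathesis of this disubstituted alkene toward the less strained isomer) and silence of the other alkenes (the trisubstituted enoate is electron-poor and the C2 methylidene is too hindered to initiate). Substrate that is picked up by Ru=CH2 instead gives the 1-vinylcyclohexene, whose terminal vinyl group cross-metathesises with 25 to the same product 27.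

Step 18
Reactants: 27 C6-acetoxy epoxycyclohexene
Product: 28 C6 dienylic alcohol (3R,4R,5S; C6 epimers)
Conditions: K2CO3 (cat.), MeOH, 0 °C
Reagents that add atoms: none
Why: Carbonate-catalysed methanolysis (transesterification) cleaves the secondary acetate while the tert-butyl ester and silyl ethers are inert, and the low temperature and catalytic base should keep the C6 alkoxide from migrating the epoxide (Payne rearrangement).

Step 19
Reactants: 28 C6 dienylic alcohol
Product: 29 bis-TBS epoxy dienone tert-butyl ester (3R,4R,5R)
Conditions: DMP, NaHCO3, CH2Cl2, 0 °C → rt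
Reagents that add atoms: none
Why: Dess–Martin oxidation of the dienylic alcohol funnels both C6 epimers into one cross-conjugated dienone, and neither C5 (no hydrogen) nor C3 and C4 are at risk under the buffered neutral conditions.

Step 20
Reactants: 29 bis-TBS epoxy dienone tert-butyl ester
Product: 30 tert-butyl ester of the target (3R,4R,5R), free C3–OH and C2–CH2OH
Conditions: HF·pyridine, pyridine, THF, 0 °C → rt
Reagents that add atoms: none
Why: Fluoride-driven desilylation with buffered HF·pyridine removes both TBS ethers under non-basic conditions that the epoxy ketone and the tert-butyl ester tolerate.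

Step 21
Reactants: 30 tert-butyl ester of the target
Product: 31 target, (E)-4-[(1R,5R,6R)-3-[(E)-hept-1-enyl]-5-hydroxy-4-(hydroxymethyl)-2-oxo-7-oxabicyclo[4.1.0]hept-3-en-1-yl]-2-methylbut-2-enoic acid
Conditions: TFA/CH2Cl2 (1:4), 0 °C
Reagents that add atoms: none
Why: Acidolysis of the tert-butyl ester (loss of isobutene through the tert-butyl cation) frees the acid without base, and the oxirane and both allylic alcohols should survive because ionisation at C3, C4, C5 and the C2 hydroxymethyl carbon is disfavoured by the conjugated C6 carbonyl.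

**Compound list**
1 | prop-2-yn-1-ol | OCC#C | starting material
2 | 4-methoxybenzyl propargyl ether | C#CCOCc1ccc(OC)cc1 | intermediate
3 | ethyl chloroformate | CCOC(=O)Cl | starting material
4 | lithium acetylide of 2 | [Li]C#CCOCc1ccc(OC)cc1 | intermediate
5 | ethyl 4-[(4-methoxybenzyl)oxy]but-2-ynoate | CCOC(=O)C#CCOCc1ccc(OC)cc1 | intermediate
6 | alkenylcopper syn adduct (Cu on C4, Sn on C5, cis) | CCOC(=O)/C([Cu])=C(/[Sn](CCCC)(CCCC)CCCC)COCc1ccc(OC)cc1 | intermediate
7 | ethyl (E)-4-[(4-methoxybenzyl)oxy]-3-(tributylstannyl)but-2-enoate | CCOC(=O)/C=C(/[Sn](CCCC)(CCCC)CCCC)COCc1ccc(OC)cc1 | intermediate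
8 | (E)-4-[(4-methoxybenzyl)oxy]-3-(tributylstannyl)but-2-en-1-ol | OC/C=C(/[Sn](CCCC)(CCCC)CCCC)COCc1ccc(OC)cc1 | intermediate
9 | tiglic acid | C/C=C(\C)C(=O)O | starting material
10 | tert-butyl tiglate | C/C=C(\C)C(=O)OC(C)(C)C | intermediate
11 | tert-butyl (E)-4-bromo-2-methylbut-2-enoate | BrC/C=C(\C)C(=O)OC(C)(C)C | intermediate
12 | tert-butyl (2E,5Z)-7-hydroxy-5-{[(4-methoxybenzyl)oxy]methyl}-2-methylhepta-2,5-dienoate | OC/C=C(/C/C=C(\C)C(=O)OC(C)(C)C)COCc1ccc(OC)cc1 | intermediate
13 | epoxy alcohol (4R,5S) | OC[C@H]1O[C@@]1(C/C=C(\C)C(=O)OC(C)(C)C)COCc1ccc(OC)cc1 | intermediate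
14 | C3 epoxy aldehyde (4S,5S) | O=C[C@H]1O[C@@]1(C/C=C(\C)C(=O)OC(C)(C)C)COCc1ccc(OC)cc1 | intermediate
15 | 2-bromoprop-2-en-1-ol | OCC(Br)=C | starting material
16 | [(2-bromoprop-2-en-1-yl)oxy](tert-butyl)dimethylsilane | C=C(Br)CO[Si](C)(C)C(C)(C)C | intermediate
17 | 2-lithioallyl TBS ether | [Li]C(=C)CO[Si](C)(C)C(C)(C)C | intermediate
18 | anti epoxy alcohol (3R,4R,5S) | C=C(CO[Si](C)(C)C(C)(C)C)[C@@H](O)[C@H]1O[C@@]1(C/C=C(\C)C(=O)OC(C)(C)C)COCc1ccc(OC)cc1 | intermediate
19 | bis-TBS PMB ether (3R,4R,5S) | C=C(CO[Si](C)(C)C(C)(C)C)[C@@H](O[Si](C)(C)C(C)(C)C)[C@H]1O[C@@]1(C/C=C(\C)C(=O)OC(C)(C)C)COCc1ccc(OC)cc1 | intermediate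
20 | C6 primary alcohol (3R,4R,5S) | C=C(CO[Si](C)(C)C(C)(C)C)[C@@H](O[Si](C)(C)C(C)(C)C)[C@H]1O[C@@]1(C/C=C(\C)C(=O)OC(C)(C)C)CO | intermediate
21 | C6 aldehyde (3R,4R,5R) | C=C(CO[Si](C)(C)C(C)(C)C)[C@@H](O[Si](C)(C)C(C)(C)C)[C@H]1O[C@@]1(C/C=C(\C)C(=O)OC(C)(C)C)C=O | intermediate
22 | ethynylmagnesium bromide | C#C[Mg]Br | starting material
23 | C6 propargylic alcohol (3R,4R,5S; C6 epimers) | C=C(CO[Si](C)(C)C(C)(C)C)[C@@H](O[Si](C)(C)C(C)(C)C)[C@H]1O[C@@]1(C/C=C(\C)C(=O)OC(C)(C)C)C(O)C#C | intermediate
24 | epoxy 1,7-enyne acetate (3R,4R,5S; C6 epimers) | C=C(CO[Si](C)(C)C(C)(C)C)[C@@H](O[Si](C)(C)C(C)(C)C)[C@H]1O[C@@]1(C/C=C(\C)C(=O)OC(C)(C)C)C(OC(C)=O)C#C | intermediate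
25 | 1-heptene | C=CCCCCC | starting material
26 | ruthenium vinylcarbene (Ru on C1, E C1'=C2', RuCl2(SIMes) fragment) | C=C(CO[Si](C)(C)C(C)(C)C)[C@@H](O[Si](C)(C)C(C)(C)C)[C@H]1O[C@@]1(C/C=C(\C)C(=O)OC(C)(C)C)C(OC(C)=O)C(/C=C/CCCCC)=[Ru](Cl)(Cl)=C1N(c2c(C)cc(C)cc2C)CCN1c1c(C)cc(C)cc1C | intermediate
27 | protected C6-acetoxy epoxycyclohexene with E-heptenyl diene (3R,4R,5S; C6 epimers) | CCCCC/C=C/C1=C(CO[Si](C)(C)C(C)(C)C)[C@@H](O[Si](C)(C)C(C)(C)C)[C@H]2O[C@@]2(C/C=C(\C)C(=O)OC(C)(C)C)C1OC(C)=O | intermediate
28 | C6 dienylic alcohol (3R,4R,5S; C6 epimers) | CCCCC/C=C/C1=C(CO[Si](C)(C)C(C)(C)C)[C@@H](O[Si](C)(C)C(C)(C)C)[C@H]2O[C@@]2(C/C=C(\C)C(=O)OC(C)(C)C)C1O | intermediate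
29 | bis-TBS epoxy dienone tert-butyl ester (3R,4R,5R) | CCCCC/C=C/C1=C(CO[Si](C)(C)C(C)(C)C)[C@@H](O[Si](C)(C)C(C)(C)C)[C@H]2O[C@@]2(C/C=C(\C)C(=O)OC(C)(C)C)C1=O | intermediate
30 | tert-butyl ester of the target (3R,4R,5R) | CCCCC/C=C/C1=C(CO)[C@@H](O)[C@H]2O[C@@]2(C/C=C(\C)C(=O)OC(C)(C)C)C1=O | intermediate
31 | CNP0332048.1 (3R,4R,5R) | CCCCC/C=C/C1=C(CO)[C@@H](O)[C@H]2O[C@@]2(C/C=C(\C)C(=O)O)C1=O | target

**Step count**
Total steps: 21. Longest linear sequence: 18 (steps 1–4, 7–9, 11–21). Steps 5–6 and step 10 are side branches.

**Steps most likely to fail**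

1. Step 17. The vinylcarbene may be captured by 1-heptene, or by the ethylene that builds up, before it reaches the hindered C2 methylidene. That would drain material into an acyclic cross-metathesis triene that does not close, while the catalyst decays at the methylidene stage. The fallback separates the two bond-forming events. It sets out from 24. Ring-closing enyne metathesis is run with Grubbs II in dilute toluene under argon with no external alkene, so the unsubstituted vinylcarbene has only the intramolecular partner. This should give the 1-vinylcyclohexene acetate F1. The monosubstituted diene terminus of F1 is then cross-metathesised with an excess of 25 (Hoveyda–Grubbs II, CH2Cl2, 40 °C), which comes back to the route at 27.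

2. Step 11. Facial selectivity at the aldehyde may be poor, for example through lithium coordination to the oxirane or PMB oxygen competing with the Felkin–Anh arrangement. The fallback sets C3 by hydride delivery instead of by C–C bond formation. It sets out from 18, taken on as the crude mixture of C3 epimers. This mixture is oxidised with Dess–Martin periodinane to the epoxy enone F2. F2 is then reduced with Zn(BH4)2 in Et2O at −20 °C. Zinc chelates the carbonyl and oxirane oxygens, and hydride arrives from the side of the C4 hydrogen. This known type of reduction of α,β-epoxy ketones gives the anti epoxy alcohol and comes back to the route at 18.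

3. Step 21. The acid may open the oxirane with help from the free C3 hydroxyl, or it may trifluoroacetylate or ionise the free allylic alcohols. The fallback reverses the order of the two unmasking events. It sets out from 29. Acidolysis (TFA/CH2Cl2, 0 °C) is done while both hydroxyls are still silylated and should give the bis-TBS acid F3. HF·pyridine in THF then removes the silyl groups and comes back to the route at 31. Any silyl ether lost in the first operation is harmless because the second removes them all.

**Further compounds**
F1 | step 17 | 1-vinylcyclohexene acetate (3R,4R,5S; C6 epimers) | C=CC1=C(CO[Si](C)(C)C(C)(C)C)[C@@H](O[Si](C)(C)C(C)(C)C)[C@H]2O[C@@]2(C/C=C(\C)C(=O)OC(C)(C)C)C1OC(C)=O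
F2 | step 11 | epoxy enone (4S,5S) | C=C(CO[Si](C)(C)C(C)(C)C)C(=O)[C@H]1O[C@@]1(C/C=C(\C)C(=O)OC(C)(C)C)COCc1ccc(OC)cc1
F3 | step 21 | bis-TBS acid (3R,4R,5R) | CCCCC/C=C/C1=C(CO[Si](C)(C)C(C)(C)C)[C@@H](O[Si](C)(C)C(C)(C)C)[C@H]2O[C@@]2(C/C=C(\C)C(=O)O)C1=O
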